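Integracin B is cut at the two bonds that join ring A to its ortho substituents: C1–C(=O) of the benzoate and C6–C(benzylic) of the 8-hydroxyundecyl chain. Both are made at once when a 3,5-bis(benzyloxy)benzyne inserts into the C2–C1 bond of an α-phenylsulfonyl dodecanoate that already carries the ring B alcohol as its ester, so the hindered 2,6-disubstituted benzoate is never made by acylation. The oxygen beside the aryne (the future C2–O of ring A) steers the carbanion to C6 and the carbonyl to C1. The precursor is the fully benzylated sulfonyl ester, built from (R)-1,2-epoxypentane twice; desulfonylation and one hydrogenolysis finish the synthesis.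

Key step: step 11

Remark on the key precursor: its acyl part has to be a twelve-carbon acid, (9R)-9-(benzyloxy)-2-(phenylsulfonyl)dodecanoate, because C2 of the acid becomes the benzylic carbon and C1 the benzoate carbonyl; an 8-benzyloxy-undecanoate would leave the ring A chain one carbon short.

Assumption: 1,3-bis(benzyloxy)-5-bromobenzene is taken as purchasable (otherwise one benzylation of 5-bromoresorcinol).

Step 1
Reactants: 1 (R)-1,2-epoxypentane; 2 6-bromohex-1-ene
Product: 4 (R)-undec-10-en-4-ol, via hex-5-enylmagnesium bromide 3 (not isolated)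
Conditions: Mg, THF, rt; then CuI (10 mol %), 1, THF, −30 → 0 °C; aq NH4Cl
Reagents that add atoms: none
Why: Copper-catalysed Grignard opening of a terminal epoxide is an SN2 attack at the unsubstituted CH2, so the C–O bond at the stereocentre is not touched and the (R)-configuration of 1 becomes that of the C4 carbinol.

Step 2
Reactants: 4 (R)-undec-10-en-4-ol; 5 1,3-bis(benzyloxy)-5-bromobenzene
Product: 7 (R)-11-[3,5-bis(benzyloxy)phenyl]undecan-4-ol, via alkylborane 6 (not isolated)
Conditions: 9-BBN (2.3 equiv), THF, 0 °C → rt; then 5, PdCl2(dppf) (5 mol %), K3PO4 (3 M aq), THF/DMF, 60 °C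
Reagents that add atoms: none
Why: Anti-Markovnikov hydroboration of the terminal alkene followed by B-alkyl Suzuki–Miyaura coupling forms the C11–aryl bond without touching the stereocentre or the benzyl ethers, the extra 9-BBN covering the free hydroxyl, whose O–B bond is hydrolysed again by the aqueous base.

Step 3
Reactants: 1 (R)-1,2-epoxypentane; 8 1-bromo-5-chloropentane
Product: 10 (R)-10-chlorodecan-4-ol, via (5-chloropentyl)magnesium bromide 9 (not isolated)
Conditions: Mg, THF, ≤ 25 °C; then CuI (10 mol %), 1, THF, −30 → 0 °C; aq NH4Cl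
Reagents that add atoms: none
Why: Magnesium inserts selectively into the C–Br bond and the copper-catalysed Grignard opening again takes place at the epoxide CH2, so the (R)-centre of 1 is carried over unchanged while the primary chloride stays inert at this temperature.

Step 4
Reactants: 10 (R)-10-chlorodecan-4-ol
Product: 11 (R)-7-(benzyloxy)-1-chlorodecane
Conditions: NaH, BnBr, DMF, 0 °C → rt
Reagents that add atoms: benzyl bromide, BrCc1ccccc1
Why: Williamson etherification of the sodium alkoxide with the far more reactive benzylic bromide protects the carbinol without affecting its configuration or the primary chloride.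

Step 5
Reactants: 11 (R)-7-(benzyloxy)-1-chlorodecane
Product: 12 (R)-7-(benzyloxy)-1-iododecane
Conditions: NaI, acetone, reflux
Reagents that add atoms: sodium iodide, [Na+].[I-]
Why: Finkelstein exchange, driven by precipitation of NaCl, converts the primary chloride into the iodide needed for a clean C-alkylation.

Step 6
Reactants: 7 (R)-11-[3,5-bis(benzyloxy)phenyl]undecan-4-ol; 13 (phenylsulfonyl)acetic acid
Product: 14 (R)-11-[3,5-bis(benzyloxy)phenyl]undecan-4-yl (phenylsulfonyl)acetate
Conditions: DCC, DMAP (10 mol %), CH2Cl2, 0 °C → rt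
Reagents that add atoms: none
Why: Steglich esterification of an unhindered acetic acid proceeds by acyl transfer to the alcohol oxygen, so the carbinol C–O bond is not broken and its (R)-configuration is retained.

Step 7
Reactants: 14 (R)-11-[3,5-bis(benzyloxy)phenyl]undecan-4-yl (phenylsulfonyl)acetate; 12 (R)-7-(benzyloxy)-1-iododecane
Product: 15 (4R)-11-[3,5-bis(benzyloxy)phenyl]undecan-4-yl (9R)-9-(benzyloxy)-2-(phenylsulfonyl)dodecanoate (both epimers at C2)
Conditions: NaH (1.0 equiv), DMF, 0 °C; then 12, rt → 45 °C
Reagents that add atoms: none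
Why: The methylene flanked by sulfone and ester is deprotonated cleanly and its soft carbanion undergoes SN2 C-alkylation with the primary iodide, a second alkylation being slow at the now tertiary centre; the new C2 centre forms without control, which is harmless because it is erased in step 12.

Step 8
Reactants: 16 3,5-bis(benzyloxy)phenol
Product: 17 3,5-bis(benzyloxy)-2-bromophenol
Conditions: NBS (1.0 equiv), CH2Cl2, −78 °C
Reagents that add atoms: N-bromosuccinimide, O=C1CCC(=O)N1Br
Why: Electrophilic aromatic bromination of the strongly activated phenol at low temperature is expected to favour the position ortho to the hydroxyl (C2 and C6 are equivalent) over the more crowded C4 between the two benzyloxy groups.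

Step 9
Reactants: 17 3,5-bis(benzyloxy)-2-bromophenol
Product: 18 [3,5-bis(benzyloxy)-2-bromophenoxy]trimethylsilane
Conditions: HMDS, THF, 70 °C; concentrate
Reagents that add atoms: hexamethyldisilazane, C[Si](C)(C)N[Si](C)(C)C
Why: O-Silylation of the phenol with hexamethyldisilazane gives the aryl silyl ether with ammonia as the only by-product, so the crude material can be taken on directly.

Step 10
Reactants: 18 [3,5-bis(benzyloxy)-2-bromophenoxy]trimethylsilane
Product: 21 3,5-bis(benzyloxy)-2-(trimethylsilyl)phenyl trifluoromethanesulfonate, via aryllithium 19 (not isolated), via lithium aryloxide 20 (not isolated)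
Conditions: n-BuLi, THF, −100 → −78 °C; then Tf2O, −100 → −78 °C
Reagents that add atoms: trifluoromethanesulfonic anhydride, O=S(=O)(OS(=O)(=O)C(F)(F)F)C(F)(F)F
Why: Bromine–lithium exchange gives the ortho-lithiated aryl silyl ether, which undergoes the 1,3 O-to-C silyl shift (retro-Brook rearrangement) to the 2-silyl phenoxide that is triflated in the same flask, the low temperature keeping the benzylic ether positions from being metalated.

Step 11
Reactants: 15 (4R)-11-[3,5-bis(benzyloxy)phenyl]undecan-4-yl (9R)-9-(benzyloxy)-2-(phenylsulfonyl)dodecanoate; 21 3,5-bis(benzyloxy)-2-(trimethylsilyl)phenyl trifluoromethanesulfonate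
Product: 23 (4R)-11-[3,5-bis(benzyloxy)phenyl]undecan-4-yl 2,4-bis(benzyloxy)-6-[(8R)-8-(benzyloxy)-1-(phenylsulfonyl)undecyl]benzoate (both epimers at the sulfonyl carbon), via 3,5-bis(benzyloxy)benzyne 22 (not isolated)
Conditions: CsF (4 equiv), MeCN/THF (2:1), 60 °C; 21 (1.6 equiv) added slowly
Reagents that add atoms: none
Why: Proposed new method: fluoride removes the silyl group of 21 with loss of triflate to give aryne 22 and also deprotonates C2 of 15, whose sulfone- and ester-stabilised carbanion adds to the aryne carbon distal to the neighbouring benzyloxy group; the aryl anion so formed, now ortho to that benzyloxy group, attacks the ester carbonyl to give a four-membered benzocyclobutenoxide, whose opening breaks the former C2–C1 bond and leaves the alkoxycarbonyl group on ring A C1 and a sulfone-stabilised anion on the carbon attached to ring A C6, which is then protonated. The closest known reaction type is the acyl-alkylation of arynes from ortho-silylaryl triflates with β-keto esters, together with the related insertions into malonates and β-keto sulfones; what is new is the migration of an ester carbonyl from an α-sulfonyl ester. No ring is closed in the product, and the only new stereocentre, the benzylic sulfone carbon, forms without control as both epimers and is erased in step 12, the two carbinol centres being remote from every charged position. The step needs regioselective addition to the unsymmetrical aryne, secured by the inductively withdrawing benzyloxy group beside the triple bond, which stabilises negative charge on the adjacent carbon and so sends the carbanion to the far one, and it needs carbonyl attack to outrun protonation, which the aprotic medium and the four-atom proximity of the ester favour. A second arylation is unlikely because the product anion is tertiary and buttressed by two ortho substituents.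

Step 12
Reactants: 23 (4R)-11-[3,5-bis(benzyloxy)phenyl]undecan-4-yl 2,4-bis(benzyloxy)-6-[(8R)-8-(benzyloxy)-1-(phenylsulfonyl)undecyl]benzoate
Product: 24 (4R)-11-[3,5-bis(benzyloxy)phenyl]undecan-4-yl 2,4-bis(benzyloxy)-6-[(8R)-8-(benzyloxy)undecyl]benzoate (penta-O-benzyl integracin B)
Conditions: Mg turnings (excess), MeOH/THF (3:1), rt → 40 °C
Reagents that add atoms: none
Why: Reductive desulfonylation by electron transfer from magnesium in methanol cleaves the activated benzylic C–S bond and the solvent protonates the resulting carbanion to a CH2 group, while the shielded 2,6-disubstituted benzoate and the benzyl ethers are inert to the reagent.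

Step 13
Reactants: 24 (4R)-11-[3,5-bis(benzyloxy)phenyl]undecan-4-yl 2,4-bis(benzyloxy)-6-[(8R)-8-(benzyloxy)undecyl]benzoate
Product: 25 integracin B
Conditions: H2 (1 atm), Pd/C (10 %), EtOAc/MeOH, rt
Reagents that add atoms: none
Why: Catalytic hydrogenolysis cleaves the four aryl benzyl ethers and the secondary alkyl benzyl ether at their benzylic C–O bonds, whereas the ester belongs to a non-benzylic secondary alcohol and the C–O bonds at both stereocentres are not benzylic, so both (R)-centres survive.

Compound list
1 | (R)-1,2-epoxypentane | CCC[C@@H]1CO1 | starting material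
2 | 6-bromohex-1-ene | C=CCCCCBr | starting material
3 | hex-5-enylmagnesium bromide | C=CCCCC[Mg]Br | intermediate
4 | (R)-undec-10-en-4-ol | CCC[C@@H](O)CCCCCC=C | intermediate
5 | 1,3-bis(benzyloxy)-5-bromobenzene | Brc1cc(OCc2ccccc2)cc(OCc2ccccc2)c1 | starting material
6 | alkylborane: 4 carrying a 9-borabicyclo[3.3.1]nonan-9-yl group on C11 and on the C4 oxygen | CCC[C@@H](OB1C2CCCC1CCC2)CCCCCCCB1C2CCCC1CCC2 | intermediate
7 | (R)-11-[3,5-bis(benzyloxy)phenyl]undecan-4-ol | CCC[C@@H](O)CCCCCCCc1cc(OCc2ccccc2)cc(OCc2ccccc2)c1 | intermediate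
8 | 1-bromo-5-chloropentane | ClCCCCCBr | starting material
9 | (5-chloropentyl)magnesium bromide | ClCCCCC[Mg]Br | intermediate
10 | (R)-10-chlorodecan-4-ol | CCC[C@@H](O)CCCCCCCl | intermediate
11 | (R)-7-(benzyloxy)-1-chlorodecane | CCC[C@@H](OCc1ccccc1)CCCCCCCl | intermediate
12 | (R)-7-(benzyloxy)-1-iododecane | CCC[C@@H](OCc1ccccc1)CCCCCCI | intermediate
13 | (phenylsulfonyl)acetic acid | OC(=O)CS(=O)(=O)c1ccccc1 | starting material
14 | (R)-11-[3,5-bis(benzyloxy)phenyl]undecan-4-yl (phenylsulfonyl)acetate | O=C(CS(=O)(=O)c1ccccc1)O[C@H](CCC)CCCCCCCc1cc(OCc2ccccc2)cc(OCc2ccccc2)c1 | intermediate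
15 | (4R)-11-[3,5-bis(benzyloxy)phenyl]undecan-4-yl (9R)-9-(benzyloxy)-2-(phenylsulfonyl)dodecanoate, both epimers at C2 | CCC[C@@H](OCc1ccccc1)CCCCCCC(S(=O)(=O)c1ccccc1)C(=O)O[C@H](CCC)CCCCCCCc1cc(OCc2ccccc2)cc(OCc2ccccc2)c1 | intermediate
16 | 3,5-bis(benzyloxy)phenol | Oc1cc(OCc2ccccc2)cc(OCc2ccccc2)c1 | starting material
17 | 3,5-bis(benzyloxy)-2-bromophenol | Oc1cc(OCc2ccccc2)cc(OCc2ccccc2)c1Br | intermediate
18 | [3,5-bis(benzyloxy)-2-bromophenoxy]trimethylsilane | C[Si](C)(C)Oc1cc(OCc2ccccc2)cc(OCc2ccccc2)c1Br | intermediate
19 | aryllithium: [3,5-bis(benzyloxy)-2-lithiophenoxy]trimethylsilane | C[Si](C)(C)Oc1cc(OCc2ccccc2)cc(OCc2ccccc2)c1[Li] | intermediate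
20 | lithium 3,5-bis(benzyloxy)-2-(trimethylsilyl)phenoxide | [Li+].[O-]c1cc(OCc2ccccc2)cc(OCc2ccccc2)c1[Si](C)(C)C | intermediate
21 | 3,5-bis(benzyloxy)-2-(trimethylsilyl)phenyl trifluoromethanesulfonate | C[Si](C)(C)c1c(OS(=O)(=O)C(F)(F)F)cc(OCc2ccccc2)cc1OCc1ccccc1 | intermediate
22 | 3,5-bis(benzyloxy)benzyne (1,2-didehydro-3,5-bis(benzyloxy)benzene) | C1#CC(OCc2ccccc2)=CC(OCc2ccccc2)=C1 | intermediate
23 | (4R)-11-[3,5-bis(benzyloxy)phenyl]undecan-4-yl 2,4-bis(benzyloxy)-6-[(8R)-8-(benzyloxy)-1-(phenylsulfonyl)undecyl]benzoate, both epimers at the sulfonyl carbon | CCC[C@@H](OCc1ccccc1)CCCCCCC(S(=O)(=O)c1ccccc1)c1cc(OCc2ccccc2)cc(OCc2ccccc2)c1C(=O)O[C@H](CCC)CCCCCCCc1cc(OCc2ccccc2)cc(OCc2ccccc2)c1 | intermediate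
24 | (4R)-11-[3,5-bis(benzyloxy)phenyl]undecan-4-yl 2,4-bis(benzyloxy)-6-[(8R)-8-(benzyloxy)undecyl]benzoate | CCC[C@@H](OCc1ccccc1)CCCCCCCc1cc(OCc2ccccc2)cc(OCc2ccccc2)c1C(=O)O[C@H](CCC)CCCCCCCc1cc(OCc2ccccc2)cc(OCc2ccccc2)c1 | intermediate
25 | integracin B, (4R)-11-(3,5-dihydroxyphenyl)undecan-4-yl 2,4-dihydroxy-6-[(8R)-8-hydroxyundecyl]benzoate | CCC[C@@H](O)CCCCCCCc1cc(O)cc(O)c1C(=O)O[C@H](CCC)CCCCCCCc1cc(O)cc(O)c1 | target

Total step count: 13.
Longest linear sequence: 7 steps (steps 1, 2, 6, 7, 11, 12, 13; the branch through steps 3, 4, 5, 7, 11, 12, 13 is equally long).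

Steps most likely to fail

Step 11 (the new method). The aryl anion may be protonated before it closes onto the ester, which would give plain α-arylation. It may instead attack sulfur, or the hindered tertiary carbanion may add so slowly that the aryne is consumed otherwise. The fallback uses known chemistry, sets out from iodide 12 and alcohol 7 and returns to the route at 24. Commercial methyl 2,4-dihydroxy-6-methylbenzoate is benzylated (BnBr, K2CO3, DMF) to methyl 2,4-bis(benzyloxy)-6-methylbenzoate F1. Lateral deprotonation of the ring methyl group (LDA, THF, −78 °C) and alkylation with 12 should give methyl 2,4-bis(benzyloxy)-6-[(8R)-8-(benzyloxy)undecyl]benzoate F2, which is saponified (KOH, DMSO/H2O, 100 °C) to 2,4-bis(benzyloxy)-6-[(8R)-8-(benzyloxy)undecyl]benzoic acid F3. The hindered acid is then used as the nucleophile in a Mitsunobu esterification. Because that reaction inverts the carbinol, 7 is first inverted (4-nitrobenzoic acid, PPh3, DIAD, THF) to (S)-11-[3,5-bis(benzyloxy)phenyl]undecan-4-yl 4-nitrobenzoate F4 and methanolysed (K2CO3, MeOH) to (S)-11-[3,5-bis(benzyloxy)phenyl]undecan-4-ol F5. Coupling of F3 with F5 (PPh3, DIAD, toluene) should then give the (R)-ester 24 by SN2 displacement, and step 13 follows.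

Step 8. Bromination may occur at C4, between the two benzyloxy groups, or twice, instead of once ortho to the hydroxyl. The fallback sets out from phenol 16 and returns at 17, replacing electrophilic substitution by directed ortho-metalation. Phenol 16 is protected (MOMCl, i-Pr2NEt, CH2Cl2) as 1,3-bis(benzyloxy)-5-(methoxymethoxy)benzene F6. Lithiation (n-BuLi, THF, −20 → 0 °C) is directed by the stronger acetal director to the position between the methoxymethoxy group and a benzyloxy group, and quenching with BrCCl2CCl2Br gives 1,5-bis(benzyloxy)-2-bromo-3-(methoxymethoxy)benzene F7. HCl in MeOH removes the acetal to give 17, and steps 9 and 10 follow.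

Step 12. Electron transfer to the crowded, poorly methanol-soluble sulfone may stall, or the magnesium methoxide formed may cause side reactions before the C–S bond is reduced. The fallback sets out from 23 and returns at 25, removing the sulfone by elimination instead of reduction. KOtBu (THF/t-BuOH, 50 °C) expels benzenesulfinate in an E2 process to give the styrene (4R)-11-[3,5-bis(benzyloxy)phenyl]undecan-4-yl 2,4-bis(benzyloxy)-6-[(1E,8R)-8-(benzyloxy)undec-1-en-1-yl]benzoate F8. The hydrogenation of step 13 (H2, Pd/C, EtOAc/MeOH) then saturates the alkene while removing the five benzyl groups and should give 25 directly.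

Further compounds
F1 | step 11 | methyl 2,4-bis(benzyloxy)-6-methylbenzoate | COC(=O)c1c(C)cc(OCc2ccccc2)cc1OCc1ccccc1
F2 | step 11 | methyl 2,4-bis(benzyloxy)-6-[(8R)-8-(benzyloxy)undecyl]benzoate | CCC[C@@H](OCc1ccccc1)CCCCCCCc1cc(OCc2ccccc2)cc(OCc2ccccc2)c1C(=O)OC
F3 | step 11 | 2,4-bis(benzyloxy)-6-[(8R)-8-(benzyloxy)undecyl]benzoic acid | CCC[C@@H](OCc1ccccc1)CCCCCCCc1cc(OCc2ccccc2)cc(OCc2ccccc2)c1C(=O)O
F4 | step 11 | (S)-11-[3,5-bis(benzyloxy)phenyl]undecan-4-yl 4-nitrobenzoate | CCC[C@H](OC(=O)c1ccc(cc1)[N+](=O)[O-])CCCCCCCc1cc(OCc2ccccc2)cc(OCc2ccccc2)c1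
F5 | step 11 | (S)-11-[3,5-bis(benzyloxy)phenyl]undecan-4-ol | CCC[C@H](O)CCCCCCCc1cc(OCc2ccccc2)cc(OCc2ccccc2)c1
F6 | step 8 | 1,3-bis(benzyloxy)-5-(methoxymethoxy)benzene | COCOc1cc(OCc2ccccc2)cc(OCc2ccccc2)c1
F7 | step 8 | 1,5-bis(benzyloxy)-2-bromo-3-(methoxymethoxy)benzene | COCOc1cc(OCc2ccccc2)cc(OCc2ccccc2)c1Br
F8 | step 12 | (4R)-11-[3,5-bis(benzyloxy)phenyl]undecan-4-yl 2,4-bis(benzyloxy)-6-[(1E,8R)-8-(benzyloxy)undec-1-en-1-yl]benzoate | CCC[C@@H](OCc1ccccc1)CCCCC/C=C/c1cc(OCc2ccccc2)cc(OCc2ccccc2)c1C(=O)O[C@H](CCC)CCCCCCCc1cc(OCc2ccccc2)cc(OCc2ccccc2)c1
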